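**Plan**

1. Retrosynthesis: the MOM ethers and the two ring A prenyl termini come off last (allyl groups stand in for prenyl until a cross-metathesis). The oxepine is then cut at both bonds that tie it to ring B: the C2–C1' biaryl bond and the O2'–CH ether bond.
2. Enabling feature: in the seven-membered ring O2'–C2'–C1'–C2–C3–CH2–CH the ether oxygen is ortho to the biaryl bond, and the stereogenic CH bears C(CH3)2OH, the mark of a phenoxide-opened 2,2-dimethyloxirane. C2 of the pyranone (ring C) is a vinylogous acyl carbon, so ring B is a C1'/O2' dinucleophile and the chromone a C2/CH dielectrophile.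
3. Key event: domino Suzuki–Miyaura coupling of a 2-iodo-3-(oxiranylmethyl)chromone with a 2-hydroxyarylboronate, then strain-releasing 7-exo epoxide opening; this formal [4+3] annulation adds ring B and closes the oxepine in one operation.
4. Forward order: ring A from 2,4,6-trihydroxyacetophenone (O-allylation, double Claisen, MOM), chain extension by enolate prenylation, ring C by enaminone annulation, epoxidation, C2 iodination, key annulation, allyl-to-prenyl metathesis, deprotection.
5. Stereochemistry: the single stereocenter is set by Shi epoxidation with the L-fructose-derived ketone, giving the (S)-epoxide (the C3 prenyl is then the only trisubstituted alkene). SN2 opening in the key step inverts it to (R).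

Key step: step 9

Remark: LDA and TMPZnCl·LiCl are taken as commercial solutions and the L-fructose-derived Shi ketone as a purchased catalyst; where a step performs the same reaction at two sites, the singly reacted species is not numbered.

**Route**

Step 1
Reactants: 1 2,4,6-trihydroxyacetophenone
Product: 2 1-[2-hydroxy-4,6-bis(prop-2-en-1-yloxy)phenyl]ethan-1-one
Conditions: allyl bromide (2.1 equiv), K2CO3, acetone, reflux
Reagents that add atoms: allyl bromide, C=CCBr
Why: Williamson ether synthesis, in which the hydroxyl hydrogen-bonded to the acetyl carbonyl is the least nucleophilic and should stay free when two equivalents of electrophile are used.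

Step 2
Reactants: 2 1-[2-hydroxy-4,6-bis(prop-2-en-1-yloxy)phenyl]ethan-1-one
Product: 3 1-[2,4,6-trihydroxy-3,5-di(prop-2-en-1-yl)phenyl]ethan-1-one
Conditions: N,N-diethylaniline, 200 °C, sealed tube
Reagents that add atoms: none
Why: twofold aromatic Claisen rearrangement ([3,3]-sigmatropic, with a Cope relay to the para position if C3 is occupied first), which can only deliver the two allyl groups to the two free ring carbons C3 and C5.

Step 3
Reactants: 3 1-[2,4,6-trihydroxy-3,5-di(prop-2-en-1-yl)phenyl]ethan-1-one
Product: 4 1-[2-hydroxy-4,6-bis(methoxymethoxy)-3,5-di(prop-2-en-1-yl)phenyl]ethan-1-one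
Conditions: MOMCl (2.2 equiv), iPr2NEt, CH2Cl2, 0 °C to rt
Reagents that add atoms: chloromethyl methyl ether (MOMCl), COCCl
Why: MOM ether formation at the para hydroxyl and at one of the two equivalent ortho hydroxyls, after which the last hydroxyl is chelated to the ketone and should resist alkylation.

Step 4
Reactants: 4 1-[2-hydroxy-4,6-bis(methoxymethoxy)-3,5-di(prop-2-en-1-yl)phenyl]ethan-1-one
Product: 6 1-[2-hydroxy-4,6-bis(methoxymethoxy)-3,5-di(prop-2-en-1-yl)phenyl]-5-methylhex-4-en-1-one, via dilithium enolate phenoxide 5 (not isolated)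
Conditions: LiN(iPr)2 (LDA, 2.2 equiv), THF, −78 °C; prenyl bromide (1.05 equiv), −78 to 0 °C; NH4Cl (aq)
Reagents that add atoms: prenyl bromide (1-bromo-3-methylbut-2-ene), CC(C)=CCBr
Why: enolate C-alkylation of the dianion of a 2-hydroxyaryl methyl ketone, in which the enolate carbon is far more nucleophilic than the lithium phenoxide and attacks the primary allylic bromide by SN2.

Step 5
Reactants: 6 1-[2-hydroxy-4,6-bis(methoxymethoxy)-3,5-di(prop-2-en-1-yl)phenyl]-5-methylhex-4-en-1-one
Product: 8 5,7-bis(methoxymethoxy)-3-(3-methylbut-2-en-1-yl)-6,8-di(prop-2-en-1-yl)-4H-chromen-4-one, via enaminone 7 (not isolated)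
Conditions: Me2NCH(OMe)2 (3 equiv), toluene, 110 °C
Reagents that add atoms: N,N-dimethylformamide dimethyl acetal, COC(OC)N(C)C
Why: enaminone condensation at the ketone α-methylene followed by intramolecular O-addition and loss of dimethylamine, the standard chromone annulation of 2-hydroxyaryl alkyl ketones, which supplies C2 and leaves the prenyl chain on C3.

Step 6
Reactants: 8 5,7-bis(methoxymethoxy)-3-(3-methylbut-2-en-1-yl)-6,8-di(prop-2-en-1-yl)-4H-chromen-4-one
Product: 9 3-{[(2S)-3,3-dimethyloxiran-2-yl]methyl}-5,7-bis(methoxymethoxy)-6,8-di(prop-2-en-1-yl)-4H-chromen-4-one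
Conditions: L-fructose-derived Shi ketone (30 mol %), Oxone (2KHSO5·KHSO4·K2SO4), K2CO3, Bu4NHSO4, MeCN/CH2(OMe)2, aq. Na2B4O7/Na2EDTA buffer, 0 °C
Reagents that add atoms: Oxone (active oxidant KHSO5), [K+].[O-]S(=O)(=O)OO
Why: Shi asymmetric epoxidation, in which the chiral dioxirane reacts through the spiro transition state that mirrors the (R)-selective one of the D-fructose ketone and should give the (S)-epoxide, and in which the electron-rich trisubstituted alkene is expected to react well ahead of the monosubstituted allyl groups and the electron-poor pyranone C2=C3 bond.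

Step 7
Reactants: 9 3-{[(2S)-3,3-dimethyloxiran-2-yl]methyl}-5,7-bis(methoxymethoxy)-6,8-di(prop-2-en-1-yl)-4H-chromen-4-one
Product: 11 3-{[(2S)-3,3-dimethyloxiran-2-yl]methyl}-2-iodo-5,7-bis(methoxymethoxy)-6,8-di(prop-2-en-1-yl)-4H-chromen-4-one, via chromon-2-ylzinc chloride 10 (not isolated)
Conditions: TMPZnCl·LiCl (1.3 equiv), THF, 25 °C; I2, −20 to 0 °C; Na2S2O3 (aq)
Reagents that add atoms: iodine, II
Why: directed zincation of the chromone C2–H (the only acidic sp2 C–H, next to the ring oxygen) with a mild zinc amide that should leave epoxide, carbonyl and acetals untouched, followed by iodolysis of the C–Zn bond.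

Step 8
Reactants: 12 4-bromobenzene-1,3-diol
Product: 13 4-(4,4,5,5-tetramethyl-1,3,2-dioxaborolan-2-yl)benzene-1,3-diol
Conditions: B2pin2, Pd(dppf)Cl2 (5 mol %), KOAc, 1,4-dioxane, 90 °C
Reagents that add atoms: bis(pinacolato)diboron, CC1(C)OB(OC1(C)C)B1OC(C)(C)C(C)(C)O1
Why: Miyaura borylation of an aryl bromide, which tolerates free phenols under the weak acetate base and places boron on the carbon ortho to one hydroxyl and para to the other.

Step 9
Reactants: 11 3-{[(2S)-3,3-dimethyloxiran-2-yl]methyl}-2-iodo-5,7-bis(methoxymethoxy)-6,8-di(prop-2-en-1-yl)-4H-chromen-4-one; 13 4-(4,4,5,5-tetramethyl-1,3,2-dioxaborolan-2-yl)benzene-1,3-diol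
Product: 15 4'-hydroxy-5,7-bis(methoxymethoxy)-6,8-di(prop-2-en-1-yl)flavone whose C3 and 2'-oxygen are bridged by CH2–CH[C(CH3)2OH] (dihydro-1-benzoxepine ring; R at the O-bearing CH), via 2'-hydroxyflavone epoxide 14 (not isolated)
Conditions: Pd(dppf)Cl2 (5 mol %), K3PO4 (4 equiv), 1,4-dioxane/H2O (9:1), 50 °C then 90 °C
Reagents that add atoms: none
Why: Zerovalent palladium inserts into the C2–I bond of the vinylogous acyl iodide 11, transmetalation with boronate 13 and reductive elimination from divalent palladium give the 2'-hydroxyflavone 14, and its ortho phenoxide then opens the pendant epoxide in the same pot. The closest known reaction types are the Suzuki–Miyaura arylation of 2-halochromones, the domino Suzuki coupling/O-cyclization of 2-hydroxyarylboronic acids onto a neighbouring electrophile (for example lactonization), and the base-mediated cyclization of ortho-(epoxyprenyl)phenols to hydroxyisopropyl cyclic ethers. The only ring closed is the oxepine, by a 7-exo-tet epoxide opening; the 8-endo alternative at the tertiary carbon would need an acid-promoted, cation-like path that the basic medium does not offer. The stereocenter is transferred, not created: backside SN2 attack should invert the (S)-epoxide carbon to the (R)-aryl ether, so the enantiopurity of step 6 carries through while the tertiary alcohol is released. The step needs coupling at one site, attack by the 2'-oxygen only, and attack at CH and not at C(CH3)2; these are secured by the single C–I bond, by the MOM ethers on the 5- and 7-oxygens together with the para position of the free 4'-oxygen (which cannot reach), and by the SN2 preference for the less substituted epoxide carbon held within reach of the 2'-phenoxide.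

Step 10
Reactants: 15 the 6,8-diallyl oxepinoflavone of step 9
Product: 16 4'-hydroxy-5,7-bis(methoxymethoxy)-6,8-bis(3-methylbut-2-en-1-yl)flavone whose C3 and 2'-oxygen are bridged by CH2–CH[C(CH3)2OH] (R at the O-bearing CH)
Conditions: 2-methylbut-2-ene (excess), second-generation Grubbs catalyst (H2IMes)(PCy3)Cl2Ru=CHPh (10 mol %), CH2Cl2, 40 °C, sealed tube
Reagents that add atoms: 2-methylbut-2-ene, CC=C(C)C
Why: olefin cross-metathesis, in which excess 2-methylbut-2-ene transfers an isopropylidene unit to each terminal allyl group with loss of propene, a reaction type that tolerates free phenols and tertiary alcohols and leaves the stereocenter untouched.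

Step 11
Reactants: 16 the 6,8-diprenyl bis-MOM oxepinoflavone of step 10
Product: 17 the target, 4',5,7-trihydroxy-6,8-bis(3-methylbut-2-en-1-yl)flavone whose C3 and 2'-oxygen are bridged by CH2–CH[C(CH3)2OH] (R at the O-bearing CH)
Conditions: HCl (3 M aq), MeOH/THF, 40 °C
Reagents that add atoms: none
Why: acid-catalysed methanolysis of the two MOM acetals under conditions mild enough that the prenyl groups, the aryl alkyl ether and the tertiary alcohol are expected to survive and the stereocenter is not touched.

**Compound list**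

1 | 2,4,6-trihydroxyacetophenone | CC(=O)c1c(O)cc(O)cc1O | starting material
2 | 1-[2-hydroxy-4,6-bis(prop-2-en-1-yloxy)phenyl]ethan-1-one | CC(=O)c1c(O)cc(OCC=C)cc1OCC=C | intermediate
3 | 1-[2,4,6-trihydroxy-3,5-di(prop-2-en-1-yl)phenyl]ethan-1-one | CC(=O)c1c(O)c(CC=C)c(O)c(CC=C)c1O | intermediate
4 | 1-[2-hydroxy-4,6-bis(methoxymethoxy)-3,5-di(prop-2-en-1-yl)phenyl]ethan-1-one | CC(=O)c1c(O)c(CC=C)c(OCOC)c(CC=C)c1OCOC | intermediate
5 | dilithium enolate phenoxide of 4 (not isolated) | [Li+].[Li+].C=C([O-])c1c([O-])c(CC=C)c(OCOC)c(CC=C)c1OCOC | intermediate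
6 | 1-[2-hydroxy-4,6-bis(methoxymethoxy)-3,5-di(prop-2-en-1-yl)phenyl]-5-methylhex-4-en-1-one | CC(C)=CCCC(=O)c1c(O)c(CC=C)c(OCOC)c(CC=C)c1OCOC | intermediate
7 | 2-[(dimethylamino)methylidene] derivative of 6, enaminone of either geometry (not isolated) | CN(C)C=C(CC=C(C)C)C(=O)c1c(O)c(CC=C)c(OCOC)c(CC=C)c1OCOC | intermediate
8 | 5,7-bis(methoxymethoxy)-3-(3-methylbut-2-en-1-yl)-6,8-di(prop-2-en-1-yl)-4H-chromen-4-one | O=c1c(CC=C(C)C)coc2c(CC=C)c(OCOC)c(CC=C)c(OCOC)c12 | intermediate
9 | 3-{[(2S)-3,3-dimethyloxiran-2-yl]methyl}-5,7-bis(methoxymethoxy)-6,8-di(prop-2-en-1-yl)-4H-chromen-4-one | O=c1c(C[C@@H]3OC3(C)C)coc2c(CC=C)c(OCOC)c(CC=C)c(OCOC)c12 | intermediate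
10 | C2-zincated 9, chromon-2-ylzinc chloride as its LiCl complex (not isolated) | O=c1c(C[C@@H]3OC3(C)C)c([Zn]Cl)oc2c(CC=C)c(OCOC)c(CC=C)c(OCOC)c12.[Li+].[Cl-] | intermediate
11 | 3-{[(2S)-3,3-dimethyloxiran-2-yl]methyl}-2-iodo-5,7-bis(methoxymethoxy)-6,8-di(prop-2-en-1-yl)-4H-chromen-4-one | O=c1c(C[C@@H]3OC3(C)C)c(I)oc2c(CC=C)c(OCOC)c(CC=C)c(OCOC)c12 | intermediate
12 | 4-bromobenzene-1,3-diol (4-bromoresorcinol) | Oc1ccc(Br)c(O)c1 | starting material
13 | 4-(4,4,5,5-tetramethyl-1,3,2-dioxaborolan-2-yl)benzene-1,3-diol | CC1(C)OB(OC1(C)C)c1ccc(O)cc1O | intermediate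
14 | 2-(2,4-dihydroxyphenyl)-3-{[(2S)-3,3-dimethyloxiran-2-yl]methyl}-5,7-bis(methoxymethoxy)-6,8-di(prop-2-en-1-yl)-4H-chromen-4-one (not isolated) | O=c1c(C[C@@H]3OC3(C)C)c(-c3ccc(O)cc3O)oc2c(CC=C)c(OCOC)c(CC=C)c(OCOC)c12 | intermediate
15 | 4'-hydroxy-5,7-bis(methoxymethoxy)-6,8-di(prop-2-en-1-yl)flavone with C3 and O2' bridged by CH2–CH[C(CH3)2OH], R at the O-bearing CH | C=CCc1c(OCOC)c(CC=C)c2oc3c(c(=O)c2c1OCOC)C[C@H](C(C)(C)O)Oc1cc(O)ccc1-3 | intermediate
16 | 4'-hydroxy-5,7-bis(methoxymethoxy)-6,8-bis(3-methylbut-2-en-1-yl)flavone with C3 and O2' bridged by CH2–CH[C(CH3)2OH], R at the O-bearing CH | CC(C)=CCc1c(OCOC)c(CC=C(C)C)c2oc3c(c(=O)c2c1OCOC)C[C@H](C(C)(C)O)Oc1cc(O)ccc1-3 | intermediate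
17 | CNP0328977.2: 4',5,7-trihydroxy-6,8-bis(3-methylbut-2-en-1-yl)flavone with C3 and O2' bridged by CH2–CH[C(CH3)2OH], R at the O-bearing CH | CC(C)=CCc1c(O)c(CC=C(C)C)c2oc3c(c(=O)c2c1O)C[C@H](C(C)(C)O)Oc1cc(O)ccc1-3 | target

**Count and risks**

Total step count: 11. Longest linear sequence: 10 steps (steps 1 to 7 and 9 to 11); step 8 prepares the ring B partner.

Steps most likely to fail:

Step 9. The electron-rich boronate may lose boron by protonation before transmetalation. Hydroxide or phosphate may open the epoxide during the basic heating, and palladium hydride may move the allyl double bonds into conjugation. The fallback makes the ether bond first and the biaryl bond second; it sets out from epoxide 9 and bromophenol 12 and comes back at 15. Silylation of the less hindered hydroxyl of 12 (iPr3SiCl, imidazole, DMF) should give 2-bromo-5-[(triisopropylsilyl)oxy]phenol F1. Its cesium phenoxide (Cs2CO3, DMF, 80 °C) should open 9 at the secondary epoxide carbon with inversion to give 3-{(2R)-2-[2-bromo-5-(triisopropylsilyloxy)phenoxy]-3-hydroxy-3-methylbutyl}-5,7-bis(methoxymethoxy)-6,8-di(prop-2-en-1-yl)-4H-chromen-4-one F2. Intramolecular direct arylation of the chromone C2–H (Pd(OAc)2, PCy3·HBF4, K2CO3, pivalic acid, N,N-dimethylacetamide, 110 °C) should then close the seven-membered ring to the 4'-O-triisopropylsilyl ether of 15 F3. Bu4NF in THF removes the silyl group to give 15.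

Step 7. Zinc-bound chloride or iodide may open the epoxide during metalation and the iodine quench, or the amide base may isomerize it to an allylic alcohol. The fallback reverses the order of iodination and epoxidation so that the epoxide never meets the zinc reagents; it sets out from chromone 8 and comes back at 11. Zincation of 8 with TMPZnCl·LiCl and iodolysis should give 2-iodo-5,7-bis(methoxymethoxy)-3-(3-methylbut-2-en-1-yl)-6,8-di(prop-2-en-1-yl)-4H-chromen-4-one F4. Shi epoxidation of F4 with the L-fructose-derived ketone under the step 6 conditions then gives 11; the C2–I bond has to survive the buffered oxidant in that variant.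

Step 11. The acid may add the freed 5- and 7-hydroxyls across the neighbouring prenyl double bonds (chroman formation) or ionize the tertiary alcohol. The fallback removes the acetals before any prenyl group exists; it sets out from 15 and comes back at 17. Methanolysis of 15 (HCl, MeOH/THF, 40 °C) should give 4',5,7-trihydroxy-6,8-di(prop-2-en-1-yl)flavone with C3 and O2' bridged by CH2–CH[C(CH3)2OH] (R) F5. Cross-metathesis of F5 with 2-methylbut-2-ene and the second-generation Grubbs catalyst, a reaction known for free ortho-allylphenols, then gives 17.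

Further compounds
F1 | step 9 | 2-bromo-5-[(triisopropylsilyl)oxy]phenol | CC(C)[Si](Oc1ccc(Br)c(O)c1)(C(C)C)C(C)C
F2 | step 9 | 3-{(2R)-2-[2-bromo-5-(triisopropylsilyloxy)phenoxy]-3-hydroxy-3-methylbutyl}-5,7-bis(methoxymethoxy)-6,8-di(prop-2-en-1-yl)-4H-chromen-4-one | O=c1c(C[C@H](C(C)(C)O)Oc3cc(O[Si](C(C)C)(C(C)C)C(C)C)ccc3Br)coc2c(CC=C)c(OCOC)c(CC=C)c(OCOC)c12
F3 | step 9 | 4'-O-triisopropylsilyl ether of 15 | C=CCc1c(OCOC)c(CC=C)c2oc3c(c(=O)c2c1OCOC)C[C@H](C(C)(C)O)Oc1cc(O[Si](C(C)C)(C(C)C)C(C)C)ccc1-3
F4 | step 7 | 2-iodo-5,7-bis(methoxymethoxy)-3-(3-methylbut-2-en-1-yl)-6,8-di(prop-2-en-1-yl)-4H-chromen-4-one | O=c1c(CC=C(C)C)c(I)oc2c(CC=C)c(OCOC)c(CC=C)c(OCOC)c12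
F5 | step 11 | 4',5,7-trihydroxy-6,8-di(prop-2-en-1-yl)flavone with C3 and O2' bridged by CH2–CH[C(CH3)2OH], R at the O-bearing CH | C=CCc1c(O)c(CC=C)c2oc3c(c(=O)c2c1O)C[C@H](C(C)(C)O)Oc1cc(O)ccc1-3
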